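The readings come from a simulation from invented constants; noise was put on by code.

Friday's run, with 1.2 equiv of partner, reads 16.2% substrate at 10.0 s, and Thursday's run, with 2.2 equiv, reads 17.3% at the same time, so I take the fall of the substrate as first-order, at a rate that the partner does not change within the scatter of these readings.

| flask | substrate | partner | remark | time |
|---|---|---|---|---|
| Friday's | 2 mM | 1.2 equiv | run made earlier |  |
| Thursday's | 2 mM | 2.2 equiv | run made earlier |  |
| west | 2.0 mM | 1.10 equiv |  | 2.0 min |
| south-west | 2.0 mM | 1.40 equiv |  | 2.0 min |

| run | time / s | target / % | substrate / % | homo product / % | side product / % |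
|---|---|---|---|---|---|
| Friday's | 10.0 | 50.1 | 16.2 | 27.3 | 4.0 |
| Friday's | 15.0 | 60.4 | 7.7 | 29.5 | 6.4 |
| Friday's | 25.0 | 65.8 | 0 | 27.3 | 5.4 |
| Friday's | 40.0 | 66.3 | 1.2 | 29.0 | 4.7 |
| Friday's | 50.0 | 65.3 | 0 | 29.3 | 3.9 |
| Friday's | 60.0 | 69.1 | 0 | 27.6 | 6.5 |
| Thursday's | 10.0 | 64.2 | 17.3 | 14.8 | 3.4 |
| Thursday's | 15.0 | 74.9 | 6.8 | 15.1 | 4.6 |
| Thursday's | 25.0 | 79.5 | 1.5 | 15.2 | 3.9 |
| Thursday's | 30.0 | 81.5 | 0 | 17.1 | 3.8 |
| Thursday's | 40.0 | 82.5 | 0 | 17.4 | 2.8 |
| Thursday's | 50.0 | 81.2 | 0 | 16.4 | 4.1 |
| Thursday's | 60.0 | 79.4 | 0 | 14.9 | 4.3 |

(readings scatter by 1 percentage point)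

* which of these there is most of at the end, counted by the substrate in it, west (homo product / side product / substrate / target)
* which of these there is most of at the end, counted by the substrate in it, south-west (homo product / side product / substrate / target)
* the largest of these amounts at the end, in percent of the substrate charged, west
* the largest of these amounts at the end, in percent of the substrate charged, south-west

- a species is counted by the substrate in it: one homo product counts as two

The mean of those two readings gives a half-life of 3.88 s, the time in which the substrate falls by half. This half-life predicts 6.86% at 15.0 s, and the runs, which did not go into it, read 7.7% and 6.8% there. The first setting is the time, and 2.0 min gives 30.9, the count of half-lives, asked time over half-life, in both west and south-west. By hand, then, I expect the time to move nothing, and Thursday's run agrees: from 30.0 s its substrate reads 0% and its target reads between 79.4% and 82.5%.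

The second setting is the partner, and it does move the end, since target reads 66.3% in Friday's run at 40.0 s and 82.5% in Thursday's run at 40.0 s. My straight line through these two readings puts target at 64.7% in west and 69.5% in south-west. The forecast, noting that “Homo product forms early and falls with more partner”, names target for west and target for south-west, with 64.3% in west, lower than my line, and 70.7% in south-west, higher than my line.

West ends with target at 63.8% and south-west with target at 70.7%.

    substrate → open intermediate (k = 0.177 s⁻¹)
    partner → second intermediate (k = 0.181 s⁻¹)
    open intermediate + second intermediate → target (k = 1550 M⁻¹ s⁻¹)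
    2 open intermediate → homo product (k = 2510 M⁻¹ s⁻¹)
    open intermediate → side product (k = 0.0931 s⁻¹)

West at 1.00 min, 15.5 half-lives in, holds the same 63.8% of target as at 2.00 min, where the count stands at 30.9. In south-west at 0.0639 min, the open intermediate is used by the target step at 2.9 times the rate of the homo step, which is the instantaneous selectivity at that moment. A neighbour, south-west with 0.560 equiv of partner, has the same count of 30.9 and reads 0% substrate at 2.00 min, with homo product at 49.4% over target at 42.2%.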